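**Plan**

1. Retrosynthetic cuts: first the cinnamate ester C(=O)–O bond; then, with a temporary formyl group placed on C3, the C3=C4 and O1–C2 bonds of the pyran ring in one retro-aldol-condensation/retro-oxa-Michael operation, leading back to a salicylaldehyde and a C5 enal.
2. Enabling feature: O1 and C4 sit on the neighbouring benzene carbons C8a and C4a (a salicylaldehyde pattern), and C2 lies β to a carbonyl carbon placed on C3. An enal iminium ion can therefore take up the phenol at C2, and its enamine can close onto the ortho-formyl carbon C4.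
3. Forward order: Duff formylation of acetovanillone; Wittig, reduction and oxidation to the (E)-silyloxy enal; an amine-catalysed domino that forms O1–C2 and then closes the pyran ring at C3–C4 (dehydration gives C3=C4). The benzene ring is bought.
4. Helpers removed afterwards: the formyl group on C3 (rhodium-mediated decarbonylation), the silyl ether on the CH2O arm, and the acetate on the ferulic phenol; the ester is made from the freed CH2OH.
5. Stereochemistry: the only stereocentre, C2 (R), is set in the key step by the (R)-configured diphenylprolinol silyl ether acting on the E enal. The E cinnamate is bought as such, and C3=C4 is cis by the ring.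

Key step: step 5

Remark: chromene numbering (O1, C2, C3, C4, C4a, C5 to C8, C8a) is used for all bicyclic compounds. Acetovanillone, 1-[(tert-butyldimethylsilyl)oxy]propan-2-one, ethyl (triphenylphosphoranylidene)acetate, (E)-4-acetoxy-3-methoxycinnamic acid and the catalyst (R)-2-[diphenyl(trimethylsilyloxy)methyl]pyrrolidine, C[Si](C)(C)OC(c1ccccc1)(c1ccccc1)[C@H]1CCCN1, are taken as commercial.

**Route**

Step 1
Reactants: 1 acetovanillone, 1-(4-hydroxy-3-methoxyphenyl)ethan-1-one
Product: 2 5-acetyl-2-hydroxy-3-methoxybenzaldehyde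
Conditions: (CH2)6N4 (2 equiv), CF3CO2H, 80 °C; then 3 M aq. HCl, 50 °C
Reagents that add atoms: hexamethylenetetramine C1N2CN3CN1CN(C2)C3 (formyl carbon); water O (formyl oxygen)
Why: Duff formylation, in which the iminium ion from protonated hexamethylenetetramine attacks the only free position ortho to the phenol (the para position carries the acetyl group) and the resulting benzylamine is oxidised by internal hydride transfer and hydrolysed to the aldehyde.

Step 2
Reactants: 3 1-[(tert-butyldimethylsilyl)oxy]propan-2-one; 4 ethyl (triphenylphosphoranylidene)acetate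
Product: 5 ethyl (2E)-4-[(tert-butyldimethylsilyl)oxy]-3-methylbut-2-enoate
Conditions: toluene, 100 °C; chromatography to remove the minor Z isomer
Reagents that add atoms: none
Why: Wittig reaction of a stabilised ylide with an α-silyloxy ketone, whose inductively activated carbonyl reacts under neutral conditions and should place the ester trans to the larger CH2OSi group (E); any Z isomer is separated.

Step 3
Reactants: 5 ethyl (2E)-4-[(tert-butyldimethylsilyl)oxy]-3-methylbut-2-enoate
Product: 6 (2E)-4-[(tert-butyldimethylsilyl)oxy]-3-methylbut-2-en-1-ol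
Conditions: i-Bu2AlH (2.2 equiv), CH2Cl2, −78 °C; aq. potassium sodium tartrate
Reagents that add atoms: none
Why: 1,2-reduction of the enoate to the allylic alcohol by i-Bu2AlH at low temperature leaves the alkene geometry and the silyl ether untouched.

Step 4
Reactants: 6 (2E)-4-[(tert-butyldimethylsilyl)oxy]-3-methylbut-2-en-1-ol
Product: 7 (2E)-4-[(tert-butyldimethylsilyl)oxy]-3-methylbut-2-enal
Conditions: MnO2 (activated, 10 equiv), CH2Cl2, rt
Reagents that add atoms: none
Why: allylic oxidation on MnO2 stops at the enal and, being neutral, should not isomerise the E double bond.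

Step 5
Reactants: 2 5-acetyl-2-hydroxy-3-methoxybenzaldehyde; 7 (2E)-4-[(tert-butyldimethylsilyl)oxy]-3-methylbut-2-enal
Product: 10 (2R)-6-acetyl-2-{[(tert-butyldimethylsilyl)oxy]methyl}-8-methoxy-2-methyl-2H-chromene-3-carbaldehyde, via enamine oxa-Michael adduct 8 (not isolated), via cyclised aldol iminium benzoate 9 (not isolated)
Conditions: (R)-2-[diphenyl(trimethylsilyloxy)methyl]pyrrolidine (20 mol %), PhCO2H (20 mol %), 4 Å molecular sieves, toluene, rt to 40 °C, dark
Reagents that add atoms: none
Why: Proposed new method: the amine condenses with enal 7 to an E-configured s-trans iminium ion, the acidic phenol of 2 adds to its fully substituted β-carbon to give enamine 8 (O1–C2 bond), the enamine carbon C3 then attacks the ortho-formyl carbon C4 to close the pyran ring as 9, and E1cB loss of water followed by hydrolysis releases 10 and the catalyst. The closest known reaction type is the diarylprolinol silyl ether catalysed domino oxa-Michael/aldol condensation of salicylaldehydes with β-monosubstituted enals to 2-substituted 2H-chromene-3-carbaldehydes, together with its achiral version with 3-methylbut-2-enal and with iminium-mediated oxygen and carbon additions to β,β-disubstituted enals that create fully substituted centres; new here is the enantioselective formation of an oxygen-bearing quaternary centre from an unsymmetrical β,β-disubstituted enal in this domino. The ring closes in a 6-(enolexo)-exo-trig aldol mode on the C3–C4 bond, and the dehydration that follows turns this bond into the C3=C4 double bond. C2 is controlled by the catalyst: the CPh2OSiMe3 group of the (R)-amine covers the Si face of the β-carbon of the (E)-iminium ion (CH2OSi trans to the iminium carbon), so the oxygen adds to the Re face and the (R) centre results. The step needs 1,4-addition to win over γ-deprotonation (dienamine formation, which would also scramble the E/Z geometry); this is helped by the electron-poor phenol of 2 (ortho-formyl, para-acetyl), which supplies phenoxide readily, by the small methyl group sitting cis to the iminium carbon, which should make the E-iminium both the more stable and the faster-reacting isomer, by the reversibility of the oxa-Michael step, so that only the adduct that cyclises leaves the equilibrium, and by the position of the acetyl group para to the oxygen, where it cannot reach the enamine. The enantiomeric purity is to be checked at 12 and, if required, raised by crystallisation.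

Step 6
Reactants: 10 (2R)-6-acetyl-2-{[(tert-butyldimethylsilyl)oxy]methyl}-8-methoxy-2-methyl-2H-chromene-3-carbaldehyde
Product: 11 1-[(2R)-2-{[(tert-butyldimethylsilyl)oxy]methyl}-8-methoxy-2-methyl-2H-chromen-6-yl]ethan-1-one
Conditions: RhCl(PPh3)3 (1.1 equiv), toluene, 90 °C, dark
Reagents that add atoms: none
Why: Tsuji–Wilkinson decarbonylation, in which oxidative addition of the formyl C–H bond to monovalent rhodium, CO extrusion to an alkenyl rhodium hydride and reductive elimination leave H on C3 with the C3=C4 bond in place, as is usual for α,β-unsaturated aldehydes; C2, the ketone and the silyl ether are not involved, and moderate temperature and exclusion of light guard against electrocyclic opening of the pyran ring.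

Step 7
Reactants: 11 1-[(2R)-2-{[(tert-butyldimethylsilyl)oxy]methyl}-8-methoxy-2-methyl-2H-chromen-6-yl]ethan-1-one
Product: 12 1-[(2R)-2-(hydroxymethyl)-8-methoxy-2-methyl-2H-chromen-6-yl]ethan-1-one
Conditions: Bu4NF (1.2 equiv), THF, 0 °C
Reagents that add atoms: none
Why: fluoride-driven cleavage of the primary silyl ether (strong Si–F bond) at 0 °C leaves the ketone, the chromene and the stereocentre untouched.

Step 8
Reactants: 12 1-[(2R)-2-(hydroxymethyl)-8-methoxy-2-methyl-2H-chromen-6-yl]ethan-1-one; 13 (E)-4-acetoxy-3-methoxycinnamic acid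
Product: 15 [(2R)-6-acetyl-8-methoxy-2-methyl-2H-chromen-2-yl]methyl (2E)-3-(4-acetoxy-3-methoxyphenyl)prop-2-enoate, via 4-acetoxy-3-methoxycinnamoyl chloride 14 (not isolated)
Conditions: 13, (COCl)2, DMF (cat.), CH2Cl2, 0 °C to rt, evaporate; then 12, pyridine, CH2Cl2, 0 °C to rt
Reagents that add atoms: none
Why: acid chloride formation by the chloroiminium route followed by acylation of the primary, neopentyl-type alcohol in pyridine; no 4-(dimethylamino)pyridine is used so that the aryl acetate is not transferred, and the E double bond of the acid is carried through unchanged.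

Step 9
Reactants: 15 [(2R)-6-acetyl-8-methoxy-2-methyl-2H-chromen-2-yl]methyl (2E)-3-(4-acetoxy-3-methoxyphenyl)prop-2-enoate
Product: 16 [(2R)-6-acetyl-8-methoxy-2-methyl-2H-chromen-2-yl]methyl (2E)-3-(4-hydroxy-3-methoxyphenyl)prop-2-enoate (CNP0168033.1)
Conditions: pyrrolidine (3 equiv), CH2Cl2, 0 °C
Reagents that add atoms: none
Why: aminolysis by pyrrolidine is selective for the activated aryl acetate (phenoxide leaving group) over the conjugated, hindered alkyl cinnamate and frees the phenol of the target without touching the stereocentre.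

**Compound list**

1 | acetovanillone, 1-(4-hydroxy-3-methoxyphenyl)ethan-1-one | CC(=O)c1ccc(O)c(OC)c1 | starting material
2 | 5-acetyl-2-hydroxy-3-methoxybenzaldehyde | CC(=O)c1cc(C=O)c(O)c(OC)c1 | intermediate
3 | 1-[(tert-butyldimethylsilyl)oxy]propan-2-one | CC(=O)CO[Si](C)(C)C(C)(C)C | starting material
4 | ethyl (triphenylphosphoranylidene)acetate | CCOC(=O)C=P(c1ccccc1)(c1ccccc1)c1ccccc1 | starting material
5 | ethyl (2E)-4-[(tert-butyldimethylsilyl)oxy]-3-methylbut-2-enoate | CCOC(=O)/C=C(\C)CO[Si](C)(C)C(C)(C)C | intermediate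
6 | (2E)-4-[(tert-butyldimethylsilyl)oxy]-3-methylbut-2-en-1-ol | OC/C=C(\C)CO[Si](C)(C)C(C)(C)C | intermediate
7 | (2E)-4-[(tert-butyldimethylsilyl)oxy]-3-methylbut-2-enal | O=C/C=C(\C)CO[Si](C)(C)C(C)(C)C | intermediate
8 | enamine oxa-Michael adduct: (2R)-1-[(1E,3R)-3-(4-acetyl-2-formyl-6-methoxyphenoxy)-4-[(tert-butyldimethylsilyl)oxy]-3-methylbut-1-en-1-yl]-2-[diphenyl(trimethylsilyloxy)methyl]pyrrolidine | CC(C)(C)[Si](C)(C)OC[C@@](Oc1c(C=O)cc(C(C)=O)cc1OC)(C)/C=C/N1CCC[C@@H]1C(c1ccccc1)(c1ccccc1)O[Si](C)(C)C | intermediate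
9 | cyclised aldol iminium benzoate: (2R)-1-{[(2R)-6-acetyl-2-{[(tert-butyldimethylsilyl)oxy]methyl}-4-hydroxy-8-methoxy-2-methylchroman-3-yl]methylidene}-2-[diphenyl(trimethylsilyloxy)methyl]pyrrolidin-1-ium benzoate, C3 and C4 not defined | C[Si](C)(C)OC(c1ccccc1)(c1ccccc1)[C@H]1CCC[N+]1=CC1C(O)c2cc(C(C)=O)cc(OC)c2O[C@@]1(C)CO[Si](C)(C)C(C)(C)C.[O-]C(=O)c1ccccc1 | intermediate
10 | (2R)-6-acetyl-2-{[(tert-butyldimethylsilyl)oxy]methyl}-8-methoxy-2-methyl-2H-chromene-3-carbaldehyde | CC(C)(C)[Si](C)(C)OC[C@@]1(C)C(C=O)=Cc2cc(C(C)=O)cc(OC)c2O1 | intermediate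
11 | 1-[(2R)-2-{[(tert-butyldimethylsilyl)oxy]methyl}-8-methoxy-2-methyl-2H-chromen-6-yl]ethan-1-one | CC(C)(C)[Si](C)(C)OC[C@@]1(C)C=Cc2cc(C(C)=O)cc(OC)c2O1 | intermediate
12 | 1-[(2R)-2-(hydroxymethyl)-8-methoxy-2-methyl-2H-chromen-6-yl]ethan-1-one | OC[C@@]1(C)C=Cc2cc(C(C)=O)cc(OC)c2O1 | intermediate
13 | (E)-4-acetoxy-3-methoxycinnamic acid | CC(=O)Oc1ccc(/C=C/C(=O)O)cc1OC | starting material
14 | (E)-4-acetoxy-3-methoxycinnamoyl chloride | CC(=O)Oc1ccc(/C=C/C(=O)Cl)cc1OC | intermediate
15 | [(2R)-6-acetyl-8-methoxy-2-methyl-2H-chromen-2-yl]methyl (2E)-3-(4-acetoxy-3-methoxyphenyl)prop-2-enoate | COc1cc(/C=C/C(=O)OC[C@@]2(C)C=Cc3cc(C(C)=O)cc(OC)c3O2)ccc1OC(C)=O | intermediate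
16 | [(2R)-6-acetyl-8-methoxy-2-methyl-2H-chromen-2-yl]methyl (2E)-3-(4-hydroxy-3-methoxyphenyl)prop-2-enoate | COc1cc(/C=C/C(=O)OC[C@@]2(C)C=Cc3cc(C(C)=O)cc(OC)c3O2)ccc1O | target

**Step count and risks**

Total steps: 9. Longest linear sequence: 8 steps (steps 2 to 9).

Steps most likely to fail:

Step 5. The enantioselectivity may be eroded by E/Z isomerisation of the iminium ion through the dienamine, or the enal may be diverted into γ-reactivity, so that the domino gives 10 in low enantiomeric purity or not at all. The fallback sets out from 2 and comes back at 11, using known chemistry only. Compound 2 is O-allylated with 2-methyl-2-vinyloxirane under zerovalent palladium catalysis (Pd2(dba)3·CHCl3, N,N'-(cyclohexane-1,2-diyl)bis[2-(diphenylphosphanyl)benzamide] as the (1R,2R) or (1S,2S) antipode, whichever gives the (R)-ether, CH2Cl2, rt). The phenol attacks the tertiary terminus of the π-allyl complex and gives 5-acetyl-2-{[(2R)-1-hydroxy-2-methylbut-3-en-2-yl]oxy}-3-methoxybenzaldehyde F1. Silylation (t-BuMe2SiCl, imidazole, DMF) gives 5-acetyl-2-{[(2R)-1-[(tert-butyldimethylsilyl)oxy]-2-methylbut-3-en-2-yl]oxy}-3-methoxybenzaldehyde F2. Aldehyde-selective Wittig methylenation (Ph3P=CH2, 1.05 equiv, THF, −78 to 0 °C) gives 1-[4-{[(2R)-1-[(tert-butyldimethylsilyl)oxy]-2-methylbut-3-en-2-yl]oxy}-3-ethenyl-5-methoxyphenyl]ethan-1-one F3. Ring-closing metathesis (second-generation Grubbs catalyst, CH2Cl2, 40 °C) then forms the same C3=C4 bond and gives 11, so steps 5 and 6 are not needed.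

Step 6. The temperature that CO extrusion needs may allow thermal electrocyclic opening and reclosure of the pyran ring (racemisation at C2), or the reaction may stall at an acyl rhodium stage. The fallback sets out from 10 and comes back at 11, and removes the formyl carbon oxidatively at or below 60 °C. Selenium-catalysed Baeyer–Villiger oxidation (30 % H2O2, bis(2-nitrophenyl) diselenide cat., CH2Cl2, rt) gives (2S)-6-acetyl-2-{[(tert-butyldimethylsilyl)oxy]methyl}-8-methoxy-2-methyl-2H-chromen-3-yl formate F4. Methanolysis (KHCO3, MeOH, 0 °C) gives (2S)-6-acetyl-2-{[(tert-butyldimethylsilyl)oxy]methyl}-8-methoxy-2-methylchroman-3-one F5. This ketone can enolise only toward the benzylic C4 and is much more acidic there than the acetyl group, so Tf2O with 2,6-di-tert-butyl-4-methylpyridine (CH2Cl2, −78 to 0 °C) gives (2S)-6-acetyl-2-{[(tert-butyldimethylsilyl)oxy]methyl}-8-methoxy-2-methyl-2H-chromen-3-yl trifluoromethanesulfonate F6. Palladium-catalysed formate reduction (Pd(OAc)2, PPh3, HCO2H, Et3N, DMF, 60 °C) gives 11. The descriptor at C2 reads S in F4 to F6 only because the oxygen on C3 changes the priority order; the spatial arrangement is unchanged.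

Step 9. Removal of the aryl acetate may be accompanied by aminolysis or conjugate addition at the cinnamate ester. The fallback sets out from 12 and comes back at 16, builds the cinnamate double bond on the substrate and needs no phenol protection. Heating 12 with 2,2-dimethyl-1,3-dioxane-4,6-dione (toluene, 90 °C) gives the malonic half ester 3-{[(2R)-6-acetyl-8-methoxy-2-methyl-2H-chromen-2-yl]methoxy}-3-oxopropanoic acid F7. Knoevenagel–Doebner condensation of F7 with vanillin (pyridine, piperidine cat., 50 °C) gives the E-configured target 16 directly, replacing steps 8 and 9.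

**Further compounds**

F1 | step 5 | 5-acetyl-2-{[(2R)-1-hydroxy-2-methylbut-3-en-2-yl]oxy}-3-methoxybenzaldehyde | OC[C@@](C)(C=C)Oc1c(C=O)cc(C(C)=O)cc1OC
F2 | step 5 | 5-acetyl-2-{[(2R)-1-[(tert-butyldimethylsilyl)oxy]-2-methylbut-3-en-2-yl]oxy}-3-methoxybenzaldehyde | CC(C)(C)[Si](C)(C)OC[C@@](C)(C=C)Oc1c(C=O)cc(C(C)=O)cc1OC
F3 | step 5 | 1-[4-{[(2R)-1-[(tert-butyldimethylsilyl)oxy]-2-methylbut-3-en-2-yl]oxy}-3-ethenyl-5-methoxyphenyl]ethan-1-one | CC(C)(C)[Si](C)(C)OC[C@@](C)(C=C)Oc1c(C=C)cc(C(C)=O)cc1OC
F4 | step 6 | (2S)-6-acetyl-2-{[(tert-butyldimethylsilyl)oxy]methyl}-8-methoxy-2-methyl-2H-chromen-3-yl formate | CC(C)(C)[Si](C)(C)OC[C@@]1(C)C(OC=O)=Cc2cc(C(C)=O)cc(OC)c2O1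
F5 | step 6 | (2S)-6-acetyl-2-{[(tert-butyldimethylsilyl)oxy]methyl}-8-methoxy-2-methylchroman-3-one | CC(C)(C)[Si](C)(C)OC[C@@]1(C)C(=O)Cc2cc(C(C)=O)cc(OC)c2O1
F6 | step 6 | (2S)-6-acetyl-2-{[(tert-butyldimethylsilyl)oxy]methyl}-8-methoxy-2-methyl-2H-chromen-3-yl trifluoromethanesulfonate | CC(C)(C)[Si](C)(C)OC[C@@]1(C)C(OS(=O)(=O)C(F)(F)F)=Cc2cc(C(C)=O)cc(OC)c2O1
F7 | step 9 | 3-{[(2R)-6-acetyl-8-methoxy-2-methyl-2H-chromen-2-yl]methoxy}-3-oxopropanoic acid | OC(=O)CC(=O)OC[C@@]1(C)C=Cc2cc(C(C)=O)cc(OC)c2O1
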